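**Plan**

- Remark on the chemistry: the target has no stereocentre and no configurationally stable axis (the SMILES carries no stereodescriptor), so it is a single achiral species and no stereocontrol is needed.
- Retrosynthetic cuts, in order: the O–Si bond on ring A and the acetate O–acyl bond on ring B; the two MOM ethers and the methyl ester (ring A carboxyl carbon taken back to CH2OH); the bond between ring A C2 and the ketone carbon; last, the C–O bond of a tether ester between the two arenes.
- Enabling feature: in ring A (the ring with OMe and CO2Me) the ketone-bearing carbon C2 has the carboxyl carbon on C1 as its ortho neighbour. Taken down to CH2–O, that carbon can carry the ring B aroyl group as a benzyl ester, which places the ester carbonyl four atoms from C2.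
- Forward: bromo alcohol 4 (ring A, three steps) and acid 8 (ring B, two steps from orcinol) are joined by Mitsunobu esterification. Bromine–lithium exchange then moves the aroyl group from O to C2 (anionic homo-Fries), which should give the tetra-ortho-substituted diaryl ketone without over-addition.
- The helpers are then removed: CH2OH → CO2H → CO2Me, MOM cleavage, chelation-controlled monoacetylation of the 2,6-dihydroxybenzoyl ring, desilylation. No ring is built; both benzene rings come from commercial arenes.

Key step: step 7

Numbers are given to substrates, intermediates and products; reagents are given by name and SMILES within the steps.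

**Route**

Step 1
Reactants: 1 methyl 3-hydroxy-5-methoxybenzoate
Product: 2 methyl 3-methoxy-5-[(triisopropylsilyl)oxy]benzoate
Conditions: TIPSCl, imidazole, DMF, rt
Reagents that add atoms: triisopropylsilyl chloride, CC(C)[Si](Cl)(C(C)C)C(C)C
Why: Standard silylation of a phenol; the bulky silyl ether protects the ring A hydroxyl and later shields both of its ortho positions.

Step 2
Reactants: 2 methyl 3-methoxy-5-[(triisopropylsilyl)oxy]benzoate
Product: 3 methyl 2-bromo-3-methoxy-5-[(triisopropylsilyl)oxy]benzoate
Conditions: NBS (1.05 equiv), MeCN, 0 °C → rt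
Reagents that add atoms: N-bromosuccinimide, O=C1CCC(=O)N1Br
Why: Electrophilic aromatic bromination; C2 is para to the silyloxy group and ortho to OMe, whereas C4 and C6 both lie next to the triisopropylsilyloxy group and should be blocked sterically.

Step 3
Reactants: 3 methyl 2-bromo-3-methoxy-5-[(triisopropylsilyl)oxy]benzoate
Product: 4 {2-bromo-3-methoxy-5-[(triisopropylsilyl)oxy]phenyl}methanol
Conditions: DIBAL-H (2.5 equiv), CH2Cl2, −78 → 0 °C; aq. Rochelle salt
Reagents that add atoms: none
Why: DIBAL-H reduction of an aryl ester to the benzylic alcohol; aryl bromide and aryl silyl ether should be inert under these conditions.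

Step 4
Reactants: 5 orcinol (5-methylbenzene-1,3-diol)
Product: 6 1,3-bis(methoxymethoxy)-5-methylbenzene
Conditions: NaH (2.4 equiv), THF/DMF, 0 °C; MOMCl (2.4 equiv), 0 °C → rt
Reagents that add atoms: chloromethyl methyl ether, COCCl
Why: Williamson-type O-alkylation of both phenols; the MOM ethers protect ring B and direct the next lithiation.

Step 5
Reactants: 6 1,3-bis(methoxymethoxy)-5-methylbenzene
Product: 8 2,6-bis(methoxymethoxy)-4-methylbenzoic acid, via [2,6-bis(methoxymethoxy)-4-methylphenyl]lithium 7 (not isolated)
Conditions: n-BuLi (1.1 equiv), THF, 0 °C; CO2, −78 °C → rt; cold 1 M HCl to pH 3–4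
Reagents that add atoms: carbon dioxide, O=C=O
Why: Directed ortho-metalation at the carbon between the two coordinating OMOM groups, followed by carboxylation of the aryllithium.

Step 6
Reactants: 4 {2-bromo-3-methoxy-5-[(triisopropylsilyl)oxy]phenyl}methanol; 8 2,6-bis(methoxymethoxy)-4-methylbenzoic acid
Product: 9 {2-bromo-3-methoxy-5-[(triisopropylsilyl)oxy]phenyl}methyl 2,6-bis(methoxymethoxy)-4-methylbenzoate
Conditions: PPh3, DIAD, THF, 0 °C → rt
Reagents that add atoms: none
Why: Mitsunobu esterification; the carboxylate attacks the activated benzylic carbon, so no acyl substitution at the hindered 2,6-disubstituted acid is required.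

Step 7
Reactants: 9 {2-bromo-3-methoxy-5-[(triisopropylsilyl)oxy]phenyl}methyl 2,6-bis(methoxymethoxy)-4-methylbenzoate
Product: 12 [2,6-bis(methoxymethoxy)-4-methylphenyl]{2-(hydroxymethyl)-6-methoxy-4-[(triisopropylsilyl)oxy]phenyl}methanone, via aryllithium 10 (not isolated), via cyclic lithium hemiketal alkoxide 11 (not isolated)
Conditions: n-BuLi (1.1 equiv), THF, −78 °C; then AcOH, −78 °C → rt
Reagents that add atoms: none
Why: Bromine–lithium exchange at C2 of ring A should outrun addition of butyllithium to the ester carbonyl at −78 °C, because that carbonyl is flanked by two ortho OMOM groups, and gives aryllithium 10. Its carbanion sits four atoms from the ester carbonyl carbon (C2–C1–CH2–O–C=O) and should add through a five-membered transition state (5-exo-trig), closing the transient 1,3-dihydroisobenzofuran ring of alkoxide 11, which is a helper only and opens to the hydroxy ketone on protonation. The closest known reaction type is the anionic homo-Fries rearrangement (1,4 O→C acyl shift) of 2-bromobenzyl benzoates, which has been applied to benzophenones with four ortho substituents. Because the carbonyl group is stored as alkoxide 11 until the quench, a second addition is excluded, and because delivery is intramolecular the congestion around the new bond (OMe and CH2O on ring A, two OMOM on ring B) should not block it. No stereocentre remains in the product, since the hemiketal carbon of 11 is racemic and is lost on ring opening. The site of bond formation is fixed by the position of bromine, and benzylic deprotonation of the ArCH2O group is the competing path that the low temperature and the fast exchange should suppress.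

Step 8
Reactants: 12 [2,6-bis(methoxymethoxy)-4-methylphenyl]{2-(hydroxymethyl)-6-methoxy-4-[(triisopropylsilyl)oxy]phenyl}methanone
Product: 14 2-[2,6-bis(methoxymethoxy)-4-methylbenzoyl]-3-methoxy-5-[(triisopropylsilyl)oxy]benzoic acid, via keto aldehyde 13 (not isolated)
Conditions: TEMPO (0.2 equiv), PhI(OAc)2 (2.5 equiv), MeCN/H2O 1:1, rt
Reagents that add atoms: water, O
Why: Nitroxyl-catalysed oxidation of a primary benzylic alcohol to the acid through the aldehyde hydrate; the open hydroxy ketone form of 12 is drained from any lactol, and no chlorine-based oxidant touches the electron-rich rings.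

Step 9
Reactants: 14 2-[2,6-bis(methoxymethoxy)-4-methylbenzoyl]-3-methoxy-5-[(triisopropylsilyl)oxy]benzoic acid
Product: 15 methyl 2-[2,6-bis(methoxymethoxy)-4-methylbenzoyl]-3-methoxy-5-[(triisopropylsilyl)oxy]benzoate
Conditions: TMSCHN2, toluene/MeOH 4:1, 0 °C → rt
Reagents that add atoms: trimethylsilyldiazomethane, C[Si](C)(C)C=[N+]=[N-]
Why: O-methylation of the carboxylic acid with a diazomethane equivalent should give the open (normal) methyl ester under base-free conditions that spare the aryl silyl ether.

Step 10
Reactants: 15 methyl 2-[2,6-bis(methoxymethoxy)-4-methylbenzoyl]-3-methoxy-5-[(triisopropylsilyl)oxy]benzoate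
Product: 16 methyl 2-(2,6-dihydroxy-4-methylbenzoyl)-3-methoxy-5-[(triisopropylsilyl)oxy]benzoate
Conditions: conc. HCl (cat.), MeOH, rt → 40 °C
Reagents that add atoms: none
Why: Acid-catalysed acetal exchange removes both MOM ethers, helped by the ortho carbonyl group; the aryl triisopropylsilyl ether, methyl ester and ketone should survive dilute methanolic acid.

Step 11
Reactants: 16 methyl 2-(2,6-dihydroxy-4-methylbenzoyl)-3-methoxy-5-[(triisopropylsilyl)oxy]benzoate
Product: 17 methyl 2-(2-acetoxy-6-hydroxy-4-methylbenzoyl)-3-methoxy-5-[(triisopropylsilyl)oxy]benzoate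
Conditions: Ac2O (1.05 equiv), pyridine, CH2Cl2, 0 °C
Reagents that add atoms: acetic anhydride, CC(=O)OC(C)=O
Why: Chelation-controlled monoacylation of a 2,6-dihydroxyaryl ketone; the two hydroxyls are equivalent, and after the first acetylation the remaining one is locked in a hydrogen bond to the ketone and should react much more slowly, while the ring A oxygen is still silylated.

Step 12
Reactants: 17 methyl 2-(2-acetoxy-6-hydroxy-4-methylbenzoyl)-3-methoxy-5-[(triisopropylsilyl)oxy]benzoate
Product: 18 penibenzophenone C, methyl 2-(2-acetoxy-6-hydroxy-4-methylbenzoyl)-5-hydroxy-3-methoxybenzoate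
Conditions: HF·pyridine, THF/pyridine, 0 °C → rt
Reagents that add atoms: none
Why: Fluoride-mediated cleavage of the aryl silyl ether in a buffered, non-basic medium, in which the aryl acetate and the methyl ester should be stable.

**Compound list**

1 | methyl 3-hydroxy-5-methoxybenzoate | COC(=O)c1cc(O)cc(OC)c1 | starting material
2 | methyl 3-methoxy-5-[(triisopropylsilyl)oxy]benzoate | COC(=O)c1cc(OC)cc(O[Si](C(C)C)(C(C)C)C(C)C)c1 | intermediate
3 | methyl 2-bromo-3-methoxy-5-[(triisopropylsilyl)oxy]benzoate | COC(=O)c1cc(O[Si](C(C)C)(C(C)C)C(C)C)cc(OC)c1Br | intermediate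
4 | {2-bromo-3-methoxy-5-[(triisopropylsilyl)oxy]phenyl}methanol | OCc1cc(O[Si](C(C)C)(C(C)C)C(C)C)cc(OC)c1Br | intermediate
5 | orcinol (5-methylbenzene-1,3-diol) | Cc1cc(O)cc(O)c1 | starting material
6 | 1,3-bis(methoxymethoxy)-5-methylbenzene | COCOc1cc(C)cc(OCOC)c1 | intermediate
7 | [2,6-bis(methoxymethoxy)-4-methylphenyl]lithium (not isolated) | [Li]c1c(OCOC)cc(C)cc1OCOC | intermediate
8 | 2,6-bis(methoxymethoxy)-4-methylbenzoic acid | COCOc1cc(C)cc(OCOC)c1C(=O)O | intermediate
9 | {2-bromo-3-methoxy-5-[(triisopropylsilyl)oxy]phenyl}methyl 2,6-bis(methoxymethoxy)-4-methylbenzoate | COCOc1cc(C)cc(OCOC)c1C(=O)OCc1cc(O[Si](C(C)C)(C(C)C)C(C)C)cc(OC)c1Br | intermediate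
10 | {2-lithio-3-methoxy-5-[(triisopropylsilyl)oxy]phenyl}methyl 2,6-bis(methoxymethoxy)-4-methylbenzoate (aryllithium, not isolated) | COCOc1cc(C)cc(OCOC)c1C(=O)OCc1cc(O[Si](C(C)C)(C(C)C)C(C)C)cc(OC)c1[Li] | intermediate
11 | lithium 1-[2,6-bis(methoxymethoxy)-4-methylphenyl]-7-methoxy-5-[(triisopropylsilyl)oxy]-1,3-dihydro-2-benzofuran-1-olate (racemic, not isolated) | [Li]OC1(c2c(OCOC)cc(C)cc2OCOC)OCc2cc(O[Si](C(C)C)(C(C)C)C(C)C)cc(OC)c21 | intermediate
12 | [2,6-bis(methoxymethoxy)-4-methylphenyl]{2-(hydroxymethyl)-6-methoxy-4-[(triisopropylsilyl)oxy]phenyl}methanone (open form; may equilibrate with its cyclic hemiketal) | COCOc1cc(C)cc(OCOC)c1C(=O)c1c(CO)cc(O[Si](C(C)C)(C(C)C)C(C)C)cc1OC | intermediate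
13 | 2-[2,6-bis(methoxymethoxy)-4-methylbenzoyl]-3-methoxy-5-[(triisopropylsilyl)oxy]benzaldehyde (not isolated in the main route) | COCOc1cc(C)cc(OCOC)c1C(=O)c1c(C=O)cc(O[Si](C(C)C)(C(C)C)C(C)C)cc1OC | intermediate
14 | 2-[2,6-bis(methoxymethoxy)-4-methylbenzoyl]-3-methoxy-5-[(triisopropylsilyl)oxy]benzoic acid | COCOc1cc(C)cc(OCOC)c1C(=O)c1c(C(=O)O)cc(O[Si](C(C)C)(C(C)C)C(C)C)cc1OC | intermediate
15 | methyl 2-[2,6-bis(methoxymethoxy)-4-methylbenzoyl]-3-methoxy-5-[(triisopropylsilyl)oxy]benzoate | COCOc1cc(C)cc(OCOC)c1C(=O)c1c(C(=O)OC)cc(O[Si](C(C)C)(C(C)C)C(C)C)cc1OC | intermediate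
16 | methyl 2-(2,6-dihydroxy-4-methylbenzoyl)-3-methoxy-5-[(triisopropylsilyl)oxy]benzoate | COC(=O)c1cc(O[Si](C(C)C)(C(C)C)C(C)C)cc(OC)c1C(=O)c1c(O)cc(C)cc1O | intermediate
17 | methyl 2-(2-acetoxy-6-hydroxy-4-methylbenzoyl)-3-methoxy-5-[(triisopropylsilyl)oxy]benzoate | COC(=O)c1cc(O[Si](C(C)C)(C(C)C)C(C)C)cc(OC)c1C(=O)c1c(O)cc(C)cc1OC(C)=O | intermediate
18 | penibenzophenone C, methyl 2-(2-acetoxy-6-hydroxy-4-methylbenzoyl)-5-hydroxy-3-methoxybenzoate (achiral) | COC(=O)c1cc(O)cc(OC)c1C(=O)c1c(O)cc(C)cc1OC(C)=O | target

**Count**

Total steps: 12. Longest linear sequence: 10 steps (steps 1–3 and 6–12); the ring B branch (steps 4 and 5) joins at step 6.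

**Steps most likely to fail, with fallbacks**

Step 2. The bromination may not distinguish cleanly between C2 and the position para to the methoxy group (C6), or may run on to a dibromide. The fallback sets out from 2 and comes back at 4, and fixes the halogen position by coordination instead of arene electronics. Compound 2 is first reduced with DIBAL-H to {3-methoxy-5-[(triisopropylsilyl)oxy]phenyl}methanol F1. Directed ortho-metalation with n-BuLi (2.3 equiv, toluene/Et2O, 0 °C → rt) should then give lithium {2-lithio-3-methoxy-5-[(triisopropylsilyl)oxy]phenyl}methanolate F2, because only C2 lies between the two coordinating groups CH2OLi and OMe, while the silyloxy group neither coordinates well nor leaves room next to it. Quenching with 1,2-dibromoethane at −78 °C should deliver 4.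

Step 7. Butyllithium may add to the ester carbonyl or remove a benzylic proton before the exchange is complete, or the aryllithium may be protonated before the acyl shift, which would return debrominated ester. The fallback sets out from 4 and 6 and comes back at 14; it joins the halves intermolecularly at the aldehyde oxidation level, where addition tolerates the congestion. Compound 6 is lithiated as in step 5 and the aryllithium 7 is quenched with DMF to give 2,6-bis(methoxymethoxy)-4-methylbenzaldehyde F3. Compound 4 is treated with n-BuLi (2.1 equiv, THF, −78 °C), which by deprotonation and bromine–lithium exchange gives the dilithio species F2 already described, and addition of F3 should give the racemic diol [2,6-bis(methoxymethoxy)-4-methylphenyl]{2-(hydroxymethyl)-6-methoxy-4-[(triisopropylsilyl)oxy]phenyl}methanol F4. Swern oxidation of both hydroxyls, which are activated before base is added so that lactol formation cannot intervene, should give keto aldehyde 13, here isolated. Pinnick oxidation (NaClO2, NaH2PO4, 2-methyl-2-butene) then gives 14.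

Step 11. The acetylation may run on to the diacetate or stop short, since the two hydroxyls differ only through hydrogen bonding. The fallback sets out from 15 and comes back at 17; it unmasks the two oxygens one after the other, so that the acylation meets a single free hydroxyl. Brief treatment of 15 with catalytic acid in MeOH at 0 °C should remove one MOM ether with help from the neighbouring carbonyl group and stop at methyl 2-[2-hydroxy-6-(methoxymethoxy)-4-methylbenzoyl]-3-methoxy-5-[(triisopropylsilyl)oxy]benzoate F5, whose new hydroxyl chelates the ketone and withdraws that help from the second MOM ether. Any material that goes on to diol 16 is not lost, since 16 lies on the main route. Acetylation of F5 (Ac2O, Et3N, DMAP, CH2Cl2) gives methyl 2-[2-acetoxy-6-(methoxymethoxy)-4-methylbenzoyl]-3-methoxy-5-[(triisopropylsilyl)oxy]benzoate F6. The last MOM ether is then cleaved with TFA in CH2Cl2 at 0 °C, a non-nucleophilic medium that should not transesterify the aryl acetate, to give 17.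

**Further compounds**

F1 | step 2 | {3-methoxy-5-[(triisopropylsilyl)oxy]phenyl}methanol | OCc1cc(OC)cc(O[Si](C(C)C)(C(C)C)C(C)C)c1
F2 | step 2 | lithium {2-lithio-3-methoxy-5-[(triisopropylsilyl)oxy]phenyl}methanolate | [Li]OCc1cc(O[Si](C(C)C)(C(C)C)C(C)C)cc(OC)c1[Li]
F3 | step 7 | 2,6-bis(methoxymethoxy)-4-methylbenzaldehyde | COCOc1cc(C)cc(OCOC)c1C=O
F4 | step 7 | [2,6-bis(methoxymethoxy)-4-methylphenyl]{2-(hydroxymethyl)-6-methoxy-4-[(triisopropylsilyl)oxy]phenyl}methanol (racemic) | COCOc1cc(C)cc(OCOC)c1C(O)c1c(CO)cc(O[Si](C(C)C)(C(C)C)C(C)C)cc1OC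
F5 | step 11 | methyl 2-[2-hydroxy-6-(methoxymethoxy)-4-methylbenzoyl]-3-methoxy-5-[(triisopropylsilyl)oxy]benzoate | COCOc1cc(C)cc(O)c1C(=O)c1c(C(=O)OC)cc(O[Si](C(C)C)(C(C)C)C(C)C)cc1OC
F6 | step 11 | methyl 2-[2-acetoxy-6-(methoxymethoxy)-4-methylbenzoyl]-3-methoxy-5-[(triisopropylsilyl)oxy]benzoate | COCOc1cc(C)cc(OC(C)=O)c1C(=O)c1c(C(=O)OC)cc(O[Si](C(C)C)(C(C)C)C(C)C)cc1OC
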